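The ratio of E to X in the charge ran from 8.67 in summer down to 0.520 in autumn, and a J takes 3 E, so I first asked how long X lasts.

| flask | X | E | remark | time |
|---|---|---|---|---|
| gamma | 0.080 M | 0.52 M | run made earlier |  |
| delta | 1.5 M | 0.52 M | run made earlier |  |
| summer | 0.060 M | 0.520 M |  | 30 min |
| dawn | 0.12 M | 0.520 M |  | 30 min |
| spring | 0.25 M | 0.520 M |  | 30 min |
| dusk | 0.50 M | 0.520 M |  | 30 min |
| autumn | 1.0 M | 0.520 M |  | 30 min |

| run | time / min | J / % | X / % |
|---|---|---|---|
| gamma | 2.00 | 0 | 86 |
| gamma | 4.00 | 3 | 77 |
| gamma | 6.00 | 1 | 67 |
| gamma | 8.00 | 9 | 56 |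
| gamma | 10.0 | 9 | 50 |
| gamma | 12.0 | 13 | 45 |
| gamma | 15.0 | 19 | 36 |
| delta | 1.33 | 0 | 89 |
| delta | 2.00 | 0 | 88 |
| delta | 3.00 | 3 | 85 |
| delta | 4.00 | 0 | 83 |
| delta | 6.00 | 0 | 77 |
| delta | 10.0 | 0 | 76 |
| delta | 15.0 | 0 | 74 |

(standard deviation of a reading: 2 percentage points)

- the numbers in the tables scatter by 2 percentage points (one standard deviation)
- a reading or a percentage of J counts all its forms, free or not
- the concentration of J that is asked is that of its free form alone
- "hardly changes" means that all values lie within two and a half points (for a concentration: within two and a half percent of the largest)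

1. [J] (only what is free in solution) at the end for summer, dawn, spring, dusk, autumn, in this order
2. the shape of the row from first to last (falls, then rises / falls all the way / rises all the way / hardly changes / rises, then falls)

I took the loss of X as proportional to [X][E]. With [E] near its charge this is a pseudo-first-order decay, and it integrates in closed form: [X] over its charge is exp(−t/τ). Gamma read 36% at 15.0 min, so the X time constant, the time in which X falls by a factor e at the E charge of these flasks, was 14.7 min.

But that was one reading. The formula gave 50.6% at 10.0 min, and gamma read 50% there, so the value held within the scatter of 2 percentage points. Did τ depend on the X charge? Delta carried 18.8 times the X of gamma, and at 2.00 min it read 88% against 87.3% from τ. So that reading showed no dependence on the X charge, at that early time.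

For summer, τ gave 13.0% of X left at 30 min. But E falls, and then t must be weighted by [E] over its charge. If each X lost took 3 E, summer spent 30.1% of its E. Taking that fall as even in time, I reckoned the mean [E] at 84.9% of the charge, and X left came to 17.6%. I committed to a value between these two. This gave X, not J: gamma had lost 64.0% of its X at 15.0 min, and J read 19%.

The forecast gave 0.034 M, 0.057 M, 0.076 M, 0.065 M and 0.034 M, with the shape rises, then falls, and it took free J as total J on the ground “Nothing in the data shows bound J”.

The flask gave 0.00303 M, 0.00350 M, 0.00362 M, 0.00283 M and 0.00234 M, with the shape rises, then falls.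

    Z → D (k = 7.08 × 10⁻⁴ /s)
    Q ⇌ J, rate k2*(cs2 - [J]) while solid is left; crystals form when [J] > cs2 (solubility = 2.30 mM, k = 0.0185 /s)
    E + J ⇌ G (K = 1.00 /M, k = 4.16 × 10⁻⁴ /M/s)
    E + Z → J (k = 0.00503 /M/s)
    E + L → Z (k = 0.00583 /M/s)
    X + E → L (k = 0.00223 /M/s)

In summer, X + E ran through the whole 30 min and left 16.5% of X, inside my bracket. In summer, E + Z had half of its turnover up to 30 min behind it at 16.3 min, and by the end summer counted 46.6% of J, with 41.5% of the X charged standing as crystals Q within that count, and free [J] was 0.00303 M against the forecast's 0.034 M. In spring, E stood at 51.5% of its charge at 15.0 min and 28.8% of its charge at 30.0 min; τ weighted by that [E] gives 30.6% of X, and spring held 30.9%.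

(The numbers in the tables were computed for an exercise, and the scatter is random.)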